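**Plan**

- Hardest point: an intact (2''E)-geranyl chain has to sit on C8, not C6, of the phloroglucinol A ring, beside a C2 stereocentre that is lost by retro-oxa-Michael ring opening in base.
- Retrosynthesis: the C8–C1'' bond is cut and traced back to an O5–C1'' ether, a bond absent from the target. The C2–C1' bond is cut to a chromone and an arylboronic acid; the benzopyranone ring is bought.
- Forward: the chain is joined to O5 of the chromone, the B ring is added to C2, the chain then walks O5 → C6 → C8 by two [3,3] shifts, and the silyl groups are removed.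
- Stereochemistry: C2 (S) comes from a Rh/chiral bisphosphine 1,4-arylation; 2''E comes from geraniol and is carried through two chair transition states.
- Enabling feature: O5 is peri to C4=O (a bidentate site for Eu(III)) and para to C8. Its only free ortho carbon is C6, and C6–C7=C8 completes the 1,5-diene for the second shift. The same ether masks the chelated 5-OH during the arylation.

Key step: step 4

Assumption: 5,7-dihydroxychromone is taken as a purchasable compound, and the (S)-biaryl bisphosphine is taken to give the 2S product by analogy with cyclic enones; if the sense proves opposite, the (R)-ligand is used.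

**Route**

Step 1
Reactants: 1 5,7-dihydroxy-4H-chromen-4-one
Product: 2 7-[(tert-butyldimethylsilyl)oxy]-5-hydroxy-4H-chromen-4-one
Conditions: TBSCl (1.1 equiv), imidazole, DMF, 0 °C → rt
Reagents that add atoms: tert-butyldimethylsilyl chloride, CC(C)(C)[Si](C)(C)Cl
Why: Chemoselective phenol silylation: the 7-OH is a free vinylogous acid, whereas the 5-OH is held in a hydrogen bond to C4=O and should stay untouched with one equivalent of TBSCl.

Step 2
Reactants: 2 7-[(tert-butyldimethylsilyl)oxy]-5-hydroxy-4H-chromen-4-one; 3 geraniol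
Product: 4 7-[(tert-butyldimethylsilyl)oxy]-5-{[(2E)-3,7-dimethylocta-2,6-dien-1-yl]oxy}-4H-chromen-4-one
Conditions: PPh3, DIAD, THF, 0 °C → rt
Reagents that add atoms: none
Why: Mitsunobu etherification: the chelated 5-OH is the only acidic site left and should displace the activated primary allylic alcohol at C1'' (SN2), so the 2''E alkene comes through unchanged and the neutral medium spares the silyl ether.

Step 3
Reactants: 4 7-[(tert-butyldimethylsilyl)oxy]-5-{[(2E)-3,7-dimethylocta-2,6-dien-1-yl]oxy}-4H-chromen-4-one; 5 {4-[(tert-butyldimethylsilyl)oxy]phenyl}boronic acid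
Product: 6 (2S)-7-[(tert-butyldimethylsilyl)oxy]-2-{4-[(tert-butyldimethylsilyl)oxy]phenyl}-5-{[(2E)-3,7-dimethylocta-2,6-dien-1-yl]oxy}-2,3-dihydro-4H-chromen-4-one
Conditions: [Rh(OH)((S)-MeO-F12-BIPHEP)]2 (3 mol% Rh), toluene/H2O (10:1), 30 °C
Reagents that add atoms: none
Why: Rh(I)-catalysed asymmetric 1,4-addition of an arylboronic acid to a chromone (Hayashi–Miyaura type): the aryl–Rh species of the C2-symmetric electron-poor bisphosphine adds to one face of C2=C3 and water protonates the Rh enolate, which sets C2 as S under base-free conditions in which the flavanone should not ring-open, while the isolated trisubstituted alkenes and the allyl aryl ether are not acceptors for aryl–Rh(I).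

Step 4
Reactants: 6 (2S)-7-[(tert-butyldimethylsilyl)oxy]-2-{4-[(tert-butyldimethylsilyl)oxy]phenyl}-5-{[(2E)-3,7-dimethylocta-2,6-dien-1-yl]oxy}-2,3-dihydro-4H-chromen-4-one
Product: 9 (2S)-7-[(tert-butyldimethylsilyl)oxy]-2-{4-[(tert-butyldimethylsilyl)oxy]phenyl}-8-[(2E)-3,7-dimethylocta-2,6-dien-1-yl]-5-hydroxy-2,3-dihydro-4H-chromen-4-one, via C6 ortho-dienone 7 (not isolated), via C8 para-dienone 8 (not isolated)
Conditions: Eu(fod)3 (10 mol%), NaHCO3 (solid), CHCl3 (acid-free), 60 °C, sealed tube
Reagents that add atoms: none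
Why: Eu(III) bound to the C4=O/O5 pair polarises the O5–C1'' bond and triggers an aromatic Claisen [3,3] shift to C6, the only free ortho carbon of O5, giving dienone 7 with the chain attached through C3''; C6–C7=C8 of 7 and the new vinyl group form a 1,5-diene, a Cope [3,3] shift moves the chain to C8 (dienone 8, attached through C1'' again), and enolisation of C5=O restores the arene and the chelated 5-OH. The closest known reaction type is the Lewis-acid-catalysed para-Claisen (Claisen–Cope) rearrangement of 5-O-prenyl flavanones and flavones to their 8-prenyl isomers. No ring is closed; both shifts pass through six-membered chair transition states on the same face of the A ring. No permanent stereocentre is made: C6 and C3'' of 7 and C8 of 8 are transient, the chair of the first shift fixes C3'' relative to C6 so that the chair of the second shift returns the methyl group cis to C1'' (2''E retained), and C2 lies outside both pericyclic arrays and sees no base. The step needs C8 over C6 selectivity, meaning the Cope shift must outrun enolisation of 7. This is secured by Eu(III) chelation of the C4=O/C5=O β-dicarbonyl unit of 7, which keeps the dienone electron-poor, and by C8 being the only carbon the migrating allyl unit can reach from C6.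

Step 5
Reactants: 9 (2S)-7-[(tert-butyldimethylsilyl)oxy]-2-{4-[(tert-butyldimethylsilyl)oxy]phenyl}-8-[(2E)-3,7-dimethylocta-2,6-dien-1-yl]-5-hydroxy-2,3-dihydro-4H-chromen-4-one
Product: 10 sophoraflavanone A, (2S)-8-[(2E)-3,7-dimethylocta-2,6-dien-1-yl]-5,7-dihydroxy-2-(4-hydroxyphenyl)-2,3-dihydro-4H-chromen-4-one
Conditions: TBAF/AcOH (1:1, 2.5 equiv each), THF, 0 °C
Reagents that add atoms: none
Why: Fluoride cleavage of aryl silyl ethers: the acetic acid buffer protonates each phenoxide as it forms, so neither retro-oxa-Michael opening at C2 nor acid-induced cyclisation of the geranyl chain onto the 7-OH should occur.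

**Compound list**

1 | 5,7-dihydroxy-4H-chromen-4-one | O=c1ccoc2cc(O)cc(O)c12 | starting material
2 | 7-[(tert-butyldimethylsilyl)oxy]-5-hydroxy-4H-chromen-4-one | CC(C)(C)[Si](C)(C)Oc1cc(O)c2c(c1)occc2=O | intermediate
3 | geraniol, (2E)-3,7-dimethylocta-2,6-dien-1-ol | CC(C)=CCC/C(C)=C/CO | starting material
4 | 7-[(tert-butyldimethylsilyl)oxy]-5-{[(2E)-3,7-dimethylocta-2,6-dien-1-yl]oxy}-4H-chromen-4-one | CC(C)=CCC/C(C)=C/COc1cc(O[Si](C)(C)C(C)(C)C)cc2occc(=O)c12 | intermediate
5 | {4-[(tert-butyldimethylsilyl)oxy]phenyl}boronic acid | CC(C)(C)[Si](C)(C)Oc1ccc(B(O)O)cc1 | starting material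
6 | (2S)-7-[(tert-butyldimethylsilyl)oxy]-2-{4-[(tert-butyldimethylsilyl)oxy]phenyl}-5-{[(2E)-3,7-dimethylocta-2,6-dien-1-yl]oxy}-2,3-dihydro-4H-chromen-4-one | CC(C)=CCC/C(C)=C/COc1cc(O[Si](C)(C)C(C)(C)C)cc2O[C@H](c3ccc(O[Si](C)(C)C(C)(C)C)cc3)CC(=O)c12 | intermediate
7 | C6 ortho-dienone: (2S)-7-[(tert-butyldimethylsilyl)oxy]-2-{4-[(tert-butyldimethylsilyl)oxy]phenyl}-6-(3,7-dimethylocta-1,6-dien-3-yl)-2,3-dihydro-4H-chromene-4,5(6H)-dione (C6 and C3'' transient, not assigned) | C=CC(C)(CCC=C(C)C)C1C(O[Si](C)(C)C(C)(C)C)=CC2=C(C1=O)C(=O)C[C@@H](c1ccc(O[Si](C)(C)C(C)(C)C)cc1)O2 | intermediate (not isolated)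
8 | C8 para-dienone: (2S)-7-[(tert-butyldimethylsilyl)oxy]-2-{4-[(tert-butyldimethylsilyl)oxy]phenyl}-8-[(2E)-3,7-dimethylocta-2,6-dien-1-yl]-2,3-dihydro-4H-chromene-4,5(8H)-dione (C8 transient, not assigned) | CC(C)=CCC/C(C)=C/CC1C(O[Si](C)(C)C(C)(C)C)=CC(=O)C2=C1O[C@H](c1ccc(O[Si](C)(C)C(C)(C)C)cc1)CC2=O | intermediate (not isolated)
9 | (2S)-7-[(tert-butyldimethylsilyl)oxy]-2-{4-[(tert-butyldimethylsilyl)oxy]phenyl}-8-[(2E)-3,7-dimethylocta-2,6-dien-1-yl]-5-hydroxy-2,3-dihydro-4H-chromen-4-one | CC(C)=CCC/C(C)=C/Cc1c(O[Si](C)(C)C(C)(C)C)cc(O)c2c1O[C@H](c1ccc(O[Si](C)(C)C(C)(C)C)cc1)CC2=O | intermediate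
10 | sophoraflavanone A, (2S)-8-[(2E)-3,7-dimethylocta-2,6-dien-1-yl]-5,7-dihydroxy-2-(4-hydroxyphenyl)-2,3-dihydro-4H-chromen-4-one | CC(C)=CCC/C(C)=C/Cc1c(O)cc(O)c2c1O[C@H](c1ccc(O)cc1)CC2=O | target

**Step count**

Total steps: 5. Longest linear sequence: 5 steps (1 → 2 → 4 → 6 → 9 → 10).

**Steps most likely to fail**

Step 4. Enolisation of the C6 dienone may outrun the Cope shift and strand the chain on C6 in its inverted form. A boat component in either shift would leak the 2''Z isomer. Lewis-acid-assisted ionisation of the O1–C2 bond in the dienones would erode C2. The fallback makes the C8–C1'' bond by cross-coupling on a chromone and sets C2 last; it sets out from 1 and 3 and comes back at 10. Compound 1 is protected on both oxygens (NaH, MOMCl, DMF) to give 5,7-bis(methoxymethoxy)-4H-chromen-4-one F1. With O5 alkylated, iodination (NIS, DMF, rt) should go to C8, which is para to O5 and the less hindered site, to give 8-iodo-5,7-bis(methoxymethoxy)-4H-chromen-4-one F2. Geraniol 3 is converted into geranyl chloride F3 (MsCl, LiCl, s-collidine, DMF, 0 °C) and then into (E)-geranyltributylstannane F4 (Bu3SnLi, THF, −78 °C). Stille coupling of F2 with F4 (Pd2(dba)3, AsPh3, DMF, 60 °C) should give 8-[(2E)-3,7-dimethylocta-2,6-dien-1-yl]-5,7-bis(methoxymethoxy)-4H-chromen-4-one F5 with the chain attached through C1''. The Rh-catalysed arylation of step 3 with 5 should then set C2 and give (2S)-2-{4-[(tert-butyldimethylsilyl)oxy]phenyl}-8-[(2E)-3,7-dimethylocta-2,6-dien-1-yl]-5,7-bis(methoxymethoxy)-2,3-dihydro-4H-chromen-4-one F6. Finally 3 M HCl in MeOH at 40 °C should remove the acetal and silyl groups to give 10.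

Step 3. Carbometalation of the electron-rich, non-chelated 5-alkoxychromone may be slower than protodeboronation of the aryl donor, and the Rh enolate may expel O1 before it is protonated. The fallback inverts the order of chain relay and stereocentre formation, so that the acceptor is a hydrogen-bond-activated 5-hydroxychromone; it sets out from 4 and comes back at 9. Compound 4 is submitted to the Eu(fod)3 conditions of step 4, or heated in N,N-diethylaniline since no stereocentre is at risk, to give 7-[(tert-butyldimethylsilyl)oxy]-8-[(2E)-3,7-dimethylocta-2,6-dien-1-yl]-5-hydroxy-4H-chromen-4-one F7. Rh-catalysed addition of 5 to F7 with the same chiral catalyst should then give 9 directly.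

Step 2. The strongly hydrogen-bonded 5-OH of the chromone may not be deprotonated by the betaine, or may attack C3'' (SN2') to give the tertiary ether. The fallback moves the etherification to the flavanone, where the hydrogen bond is weaker; it sets out from 2 and comes back at 6. Rh-catalysed addition of 5 to 2 should give (2S)-7-[(tert-butyldimethylsilyl)oxy]-2-{4-[(tert-butyldimethylsilyl)oxy]phenyl}-5-hydroxy-2,3-dihydro-4H-chromen-4-one F8. Mitsunobu reaction of F8 with 3 (PPh3, DIAD, THF) should then give 6.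

**Further compounds**

F1 | step 4 | 5,7-bis(methoxymethoxy)-4H-chromen-4-one | COCOc1cc(OCOC)c2c(c1)occc2=O
F2 | step 4 | 8-iodo-5,7-bis(methoxymethoxy)-4H-chromen-4-one | COCOc1cc(OCOC)c2c(c1I)occc2=O
F3 | step 4 | geranyl chloride, (2E)-1-chloro-3,7-dimethylocta-2,6-diene | CC(C)=CCC/C(C)=C/CCl
F4 | step 4 | (E)-geranyltributylstannane | CCCC[Sn](CCCC)(CCCC)C/C=C(\C)CCC=C(C)C
F5 | step 4 | 8-[(2E)-3,7-dimethylocta-2,6-dien-1-yl]-5,7-bis(methoxymethoxy)-4H-chromen-4-one | CC(C)=CCC/C(C)=C/Cc1c(OCOC)cc(OCOC)c2c1occc2=O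
F6 | step 4 | (2S)-2-{4-[(tert-butyldimethylsilyl)oxy]phenyl}-8-[(2E)-3,7-dimethylocta-2,6-dien-1-yl]-5,7-bis(methoxymethoxy)-2,3-dihydro-4H-chromen-4-one | CC(C)=CCC/C(C)=C/Cc1c(OCOC)cc(OCOC)c2c1O[C@H](c1ccc(O[Si](C)(C)C(C)(C)C)cc1)CC2=O
F7 | step 3 | 7-[(tert-butyldimethylsilyl)oxy]-8-[(2E)-3,7-dimethylocta-2,6-dien-1-yl]-5-hydroxy-4H-chromen-4-one | CC(C)=CCC/C(C)=C/Cc1c(O[Si](C)(C)C(C)(C)C)cc(O)c2c1occc2=O
F8 | step 2 | (2S)-7-[(tert-butyldimethylsilyl)oxy]-2-{4-[(tert-butyldimethylsilyl)oxy]phenyl}-5-hydroxy-2,3-dihydro-4H-chromen-4-one | CC(C)(C)[Si](C)(C)Oc1cc(O)c2c(c1)O[C@H](c1ccc(O[Si](C)(C)C(C)(C)C)cc1)CC2=O
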